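**Plan**

1. Retrosynthesis: the acetate and the ring B carbinol are made last. The bond between the acetoxy-bearing carbon and ring B is cut as an aldol bond, giving a trans-hydrindenone (rings A and B) and an α-silyloxy aldehyde that carries ring C. The tertiary alcohol/aldehyde pair of ring C goes back to a Sharpless epoxide of a cyclohexenylmethanol, and that to (S)-4-bromo-3,3-dimethylcyclohexanone.
2. Ring C is numbered C1' (carbinol), C4' (CHBr), C5' (CMe2), C6' (CH2 between C1' and C5'). C1' and C4' are 1,4-related across the C5'Me2–C6'H2 arc, so taking out C6' leaves a cyclopentanone whose C=O and C–Br carbons both flank CMe2, the skeleton of prochiral 2,2-dimethylcyclopentane-1,3-dione. Ring C is therefore built as a cyclopentane, the neopentyl C–Br bond is set there by SN2 inversion, and the ring is then enlarged by inserting C6' between C1' and C5'.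
3. Forward order: dione, carbinol, bromide, ring enlargement (ring C), vinyl triflate, allylic alcohol, epoxide, diol, aldehyde. Separately ring A (from 2-methylcyclohexane-1,3-dione), then ring B (Wacker/aldol annulation), ketal, hydroboration, methyl addition, re-formed enone. Then 1,4-hydrosilylation, aldol union, acetylation, ketone reduction, desilylation.
4. Stereochemistry: two oxazaborolidine desymmetrisations (C4' and the ring A C–Br carbon, each after inversion, plus the angular carbon); D-(−)-tartrate epoxidation (C1'); the angular methyl directs hydroboration, methyl addition, conjugate hydride delivery and enolate attack; an open-transition-state aldol sets the acetoxy carbon; a hindered hydride sets the ring B carbinol.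

Key step: step 3

Assumption: the facial sense quoted for the oxazaborolidine reductions and the titanium–tartrate epoxidation follows the usual empirical models, and the C4'/C1' relationship in ring C is fixed by two independent absolute inductions, not by the mobile ring itself.

**Fragment with ring C**

Step 1
Reactants: 1 2,2-dimethylcyclopentane-1,3-dione
Product: 2 (R)-3-hydroxy-2,2-dimethylcyclopentan-1-one
Conditions: (S)-1-methyl-3,3-diphenyl-tetrahydro-pyrrolo[1,2-c][1,3,2]oxazaborole [(S)-Me-CBS, 0.2 equiv], catecholborane, toluene, −78 to −40 °C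
Reagents that add atoms: none
Why: Corey–Bakshi–Shibata desymmetrising mono-reduction of the prochiral 1,3-dione, in which the catalyst distinguishes the quaternary carbon (large) from CH2 (small) and should give the (R)-carbinol, fixing the absolute configuration of the future C4'.

Step 2
Reactants: 2 (R)-3-hydroxy-2,2-dimethylcyclopentan-1-one
Product: 3 (S)-3-bromo-2,2-dimethylcyclopentan-1-one
Conditions: CBr4, (n-C8H17)3P, toluene, 60 °C
Reagents that add atoms: tetrabromomethane, BrC(Br)(Br)Br
Why: Appel reaction in its trialkylphosphine variant for hindered alcohols, in which bromide displaces the alkoxyphosphonium group by SN2 with inversion ((R)-C–O to (S)-C–Br) on a five-membered ring, where backside attack next to the quaternary carbon is least encumbered and no α-hydrogen lies between carbonyl and leaving group.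

Step 3
Reactants: 3 (S)-3-bromo-2,2-dimethylcyclopentan-1-one
Product: 6 (S)-4-bromo-3,3-dimethylcyclohexan-1-one, via dibromomethyl carbinolate 4 (not isolated), via lithium enolate 5 (not isolated)
Conditions: CH2Br2, lithium 2,2,6,6-tetramethylpiperidide, THF, −78 °C; then n-BuLi, −95 to −78 °C; AcOH, −78 °C
Reagents that add atoms: dibromomethane, BrCBr
Why: β-Oxido carbenoid one-carbon ring enlargement: LiCHBr2, made in the presence of 3, adds to the ketone to give 4; bromine–lithium exchange with n-BuLi gives the α-bromo-α-lithio carbinolate, and a 1,2-shift of a ring carbon onto the carbenoid carbon with loss of LiBr gives the six-ring enolate 5, which is protonated cold. The closest known reaction type is this same homologation of cycloalkanones, for which the more substituted α-carbon is reported to migrate. No ring is closed by cyclisation; the cyclopentane grows to the cyclohexane by insertion of the carbenoid carbon (C6') between the carbonyl carbon (C1') and the quaternary carbon (C5'). No new stereocenter is formed, and the C–Br carbon (C4') is neither the migrating atom nor enolisable, so it is carried through unchanged. The step needs regioselection (migration of CMe2, not CH2), which rests on the migratory preference of these carbenoids, and chemoselection (exchange at the geminal dibromide, not at the neopentyl secondary bromide), which rests on the much faster exchange of CHBr2 and on the low temperature; the cold quench also keeps enolate 5 from displacing the 1,3-related bromide.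

Step 4
Reactants: 6 (S)-4-bromo-3,3-dimethylcyclohexan-1-one
Product: 7 (4S)-4-bromo-5,5-dimethylcyclohex-1-en-1-yl trifluoromethanesulfonate
Conditions: KN(SiMe3)2, PhNTf2, THF, −78 °C
Reagents that add atoms: N-phenylbis(trifluoromethanesulfonimide), O=S(=O)(N(c1ccccc1)S(=O)(=O)C(F)(F)F)C(F)(F)F
Why: Kinetic enolate triflation, in which the amide base removes the less hindered α-proton at C2' (C6' is neopentyl) and trapping fixes the double bond at C1'=C2'.

Step 5
Reactants: 7 (4S)-4-bromo-5,5-dimethylcyclohex-1-en-1-yl trifluoromethanesulfonate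
Product: 8 [(4S)-4-bromo-5,5-dimethylcyclohex-1-en-1-yl]methanol
Conditions: Bu3SnCH2OH, Pd(PPh3)4 (cat.), LiCl, 1,4-dioxane, 95 °C
Reagents that add atoms: (tributylstannyl)methanol, CCCC[Sn](CCCC)(CCCC)CO
Why: Migita–Kosugi–Stille hydroxymethylation, in which zerovalent palladium inserts into the vinyl C–OTf bond, CH2OH is transferred from tin and reductive elimination gives the allylic alcohol, while the unactivated secondary alkyl bromide should not react.

Step 6
Reactants: 8 [(4S)-4-bromo-5,5-dimethylcyclohex-1-en-1-yl]methanol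
Product: 9 [(1R,4S,6R)-4-bromo-3,3-dimethyl-7-oxabicyclo[4.1.0]heptan-1-yl]methanol
Conditions: Ti(OiPr)4 (cat.), D-(−)-diisopropyl tartrate, t-BuOOH, 4 Å MS, CH2Cl2, −20 °C
Reagents that add atoms: tert-butyl hydroperoxide, CC(C)(C)OO
Why: Katsuki–Sharpless asymmetric epoxidation of a 2,3-disubstituted allylic alcohol, in which the D-(−)-tartrate titanium catalyst delivers oxygen to one alkene face under reagent control and so sets C1' (R) independently of the remote C4' centre.

Step 7
Reactants: 9 [(1R,4S,6R)-4-bromo-3,3-dimethyl-7-oxabicyclo[4.1.0]heptan-1-yl]methanol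
Product: 10 (1R,4S)-4-bromo-1-(hydroxymethyl)-3,3-dimethylcyclohexan-1-ol
Conditions: i-Bu2AlH, CH2Cl2, −20 to 0 °C; aq. potassium sodium tartrate
Reagents that add atoms: none
Why: Regioselective reductive opening of a 2,3-epoxy alcohol, in which hydride attacks the secondary epoxide carbon C2' (C1' is fully substituted) in a trans-diaxial opening, leaving the tertiary C1'–O bond and its configuration intact.

Step 8
Reactants: 10 (1R,4S)-4-bromo-1-(hydroxymethyl)-3,3-dimethylcyclohexan-1-ol
Product: 11 (1R,4S)-4-bromo-3,3-dimethyl-1-(triethylsilyloxy)-1-[(triethylsilyloxy)methyl]cyclohexane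
Conditions: Et3SiOTf, 2,6-lutidine, CH2Cl2, −78 to 0 °C
Reagents that add atoms: triethylsilyl trifluoromethanesulfonate, CC[Si](CC)(CC)OS(=O)(=O)C(F)(F)F
Why: Silyl triflate silylation, which is reactive enough to protect the hindered tertiary hydroxyl as well as the primary one.

Step 9
Reactants: 11 (1R,4S)-4-bromo-3,3-dimethyl-1-(triethylsilyloxy)-1-[(triethylsilyloxy)methyl]cyclohexane
Product: 12 (1R,4S)-4-bromo-3,3-dimethyl-1-(triethylsilyloxy)cyclohexane-1-carbaldehyde
Conditions: (COCl)2, DMSO, CH2Cl2, −78 to −30 °C; then Et3N, −78 °C to rt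
Reagents that add atoms: none
Why: Swern oxidation of a bis(triethylsilyl) ether, in which the activated sulfoxide cleaves only the unhindered primary Si–O bond and oxidises that carbon to the aldehyde while the tertiary silyl ether stays.

**Fragment with rings A and B**

Step 10
Reactants: 13 2-methylcyclohexane-1,3-dione; 14 allyl bromide
Product: 15 2-allyl-2-methylcyclohexane-1,3-dione
Conditions: 1 M aq. NaOH, Bu4NI (cat.), rt
Reagents that add atoms: none
Why: C-Alkylation of the cyclic 1,3-dione enolate with an allylic halide, which creates the quaternary carbon as a prostereogenic centre.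

Step 11
Reactants: 15 2-allyl-2-methylcyclohexane-1,3-dione
Product: 16 (2R,3R)-2-allyl-3-hydroxy-2-methylcyclohexan-1-one
Conditions: (S)-Me-CBS oxazaborolidine (0.2 equiv), catecholborane, toluene, −78 to −50 °C
Reagents that add atoms: none
Why: Corey–Bakshi–Shibata desymmetrisation, in which hydride is delivered to one enantiotopic carbonyl from the methyl-bearing face, so the carbinol and the quaternary carbon are set together with hydroxyl cis to allyl.

Step 12
Reactants: 16 (2R,3R)-2-allyl-3-hydroxy-2-methylcyclohexan-1-one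
Product: 17 (2S,3S)-2-allyl-3-bromo-2-methylcyclohexan-1-one
Conditions: CBr4, (n-C8H17)3P, toluene, 65 °C
Reagents that add atoms: tetrabromomethane, BrC(Br)(Br)Br
Why: Appel reaction as in step 2, an SN2 displacement with inversion that turns the carbinol trans to methyl into the bromide cis to methyl (the later equatorial C–Br next to the angular carbon).

Step 13
Reactants: 17 (2S,3S)-2-allyl-3-bromo-2-methylcyclohexan-1-one
Product: 18 (2S,3S)-3-bromo-2-methyl-2-(2-oxopropyl)cyclohexan-1-one
Conditions: PdCl2 (cat.), CuCl, O2 (1 atm), DMF/H2O, rt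
Reagents that add atoms: water, O
Why: Tsuji–Wacker oxidation, in which Markovnikov hydroxypalladation of the terminal alkene gives the methyl ketone and leaves the alkyl bromide and ring ketone untouched.

Step 14
Reactants: 18 (2S,3S)-3-bromo-2-methyl-2-(2-oxopropyl)cyclohexan-1-one
Product: 19 (7S,7aS)-7-bromo-7a-methyl-1,4,5,6,7,7a-hexahydro-2H-inden-2-one
Conditions: KOH, MeOH, 0 °C to rt
Reagents that add atoms: none
Why: Intramolecular aldol condensation of the 1,4-diketone, in which the methyl-ketone enolate adds to the ring carbonyl and dehydration gives the fused cyclopentenone (ring B), the bridged alternative aldol being reversible.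

Step 15
Reactants: 19 (7S,7aS)-7-bromo-7a-methyl-1,4,5,6,7,7a-hexahydro-2H-inden-2-one
Product: 20 (7'S,7a'S)-7'-bromo-7a'-methyl-1',3',5',6',7',7a'-hexahydrospiro[[1,3]dioxolane-2,2'-indene]
Conditions: HOCH2CH2OH, p-TsOH (cat.), benzene, reflux, Dean–Stark
Reagents that add atoms: ethylene glycol, OCCO
Why: Acid-catalysed dioxolane formation with the usual migration of the enone double bond out of conjugation into ring A (C3a'=C4'), which masks the ketone and exposes C4' for oxidation.

Step 16
Reactants: 20 (7'S,7a'S)-7'-bromo-7a'-methyl-1',3',5',6',7',7a'-hexahydrospiro[[1,3]dioxolane-2,2'-indene]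
Product: 22 (3a'S,7'S,7a'S)-7'-bromo-7a'-methylhexahydrospiro[[1,3]dioxolane-2,2'-inden]-4'(1'H)-one, via alkylborane 21 (not isolated)
Conditions: BH3·THF, THF, 0 °C to rt; then N-methylmorpholine N-oxide, Pr4N[RuO4] (cat.), 4 Å MS, CH2Cl2, rt
Reagents that add atoms: N-methylmorpholine N-oxide, C[N+]1([O-])CCOCC1
Why: Brown hydroboration on the alkene face opposite the angular methyl (syn addition, H to C3a' and B to C4') sets the trans ring fusion, and perruthenate/N-oxide oxidation of the alkylborane gives the C4' ketone directly.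

Step 17
Reactants: 22 (3a'S,7'S,7a'S)-7'-bromo-7a'-methylhexahydrospiro[[1,3]dioxolane-2,2'-inden]-4'(1'H)-one
Product: 24 (3aS,4R,7S,7aS)-7-bromo-4-hydroxy-4,7a-dimethyloctahydro-2H-inden-2-one, via ketal carbinol 23 (not isolated)
Conditions: MeMgBr, CeCl3, THF, −78 °C; then 1 M aq. HCl, THF, rt
Reagents that add atoms: methylmagnesium bromide, C[Mg]Br
Why: Cerium-assisted Grignard addition, in which axial attack is blocked by the 1,3-diaxial angular methyl so that methyl enters equatorially and the new tertiary hydroxyl is axial, cis to the angular methyl; the acid then hydrolyses the dioxolane.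

Step 18
Reactants: 24 (3aS,4R,7S,7aS)-7-bromo-4-hydroxy-4,7a-dimethyloctahydro-2H-inden-2-one
Product: 25 (4R,7S,7aS)-7-bromo-4-hydroxy-4,7a-dimethyl-1,4,5,6,7,7a-hexahydro-2H-inden-2-one
Conditions: 2-iodoxybenzoic acid (IBX), DMSO–toluene, 75 °C
Reagents that add atoms: none
Why: IBX dehydrogenation through the enol, which can only form the C3=C3a enone because C7a is quaternary, and so provides the handle for a regiodefined enolate; the C3a centre is set again in step 20.

Step 19
Reactants: 25 (4R,7S,7aS)-7-bromo-4-hydroxy-4,7a-dimethyl-1,4,5,6,7,7a-hexahydro-2H-inden-2-one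
Product: 26 (4R,7S,7aS)-7-bromo-4,7a-dimethyl-4-(triethylsilyloxy)-1,4,5,6,7,7a-hexahydro-2H-inden-2-one
Conditions: Et3SiOTf, 2,6-lutidine, CH2Cl2, −78 to 0 °C
Reagents that add atoms: triethylsilyl trifluoromethanesulfonate, CC[Si](CC)(CC)OS(=O)(=O)C(F)(F)F
Why: Silyl triflate protection of the hindered tertiary alcohol, so that no acidic proton is present in the enolate steps.

**Union and end game**

Step 20
Reactants: 26 (4R,7S,7aS)-7-bromo-4,7a-dimethyl-4-(triethylsilyloxy)-1,4,5,6,7,7a-hexahydro-2H-inden-2-one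
Product: 27 (3aS,4R,7S,7aS)-7-bromo-2-[dimethyl(phenyl)silyloxy]-4,7a-dimethyl-4-(triethylsilyloxy)-3a,4,5,6,7,7a-hexahydro-1H-indene
Conditions: [(Ph3P)CuH]6 (5 mol%), PhMe2SiH, toluene, rt
Reagents that add atoms: dimethylphenylsilane, C[SiH](C)c1ccccc1
Why: Copper hydride catalysed 1,4-hydrosilylation of the enone, in which hydride adds to C3a from the face opposite the angular methyl and the axial silyloxy group, giving the trans ring fusion and, regiospecifically, the C2=C3 enol silane.

Step 21
Reactants: 27 (3aS,4R,7S,7aS)-7-bromo-2-[dimethyl(phenyl)silyloxy]-4,7a-dimethyl-4-(triethylsilyloxy)-3a,4,5,6,7,7a-hexahydro-1H-indene; 12 (1R,4S)-4-bromo-3,3-dimethyl-1-(triethylsilyloxy)cyclohexane-1-carbaldehyde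
Product: 29 (3R,3aS,4R,7S,7aS)-7-bromo-3-{(R)-[(1R,4S)-4-bromo-3,3-dimethyl-1-(triethylsilyloxy)cyclohexyl](hydroxy)methyl}-4,7a-dimethyl-4-(triethylsilyloxy)octahydro-2H-inden-2-one, via O-silyl aldol 28 (not isolated)
Conditions: (Me2N)3S[Me3SiF2] (10 mol%), THF, −78 °C; then aq. citric acid, THF, 0 °C
Reagents that add atoms: none
Why: Fluoride-promoted aldol addition of the enol silane (naked enolate, open transition state), which favours the syn adduct whatever the enolate geometry, whereas a closed Zimmerman–Traxler transition state from this E-enolate would give anti; the aldehyde approaches C3 from the face opposite the angular methyl and the C4 silyloxy group, setting C3 and the carbinol carbon, and mild acid removes the labile secondary silyl group.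

Step 22
Reactants: 29 (the aldol of step 21)
Product: 30 (R)-[(1R,4S)-4-bromo-3,3-dimethyl-1-(triethylsilyloxy)cyclohexyl][(1R,3aS,4S,7R,7aS)-4-bromo-3a,7-dimethyl-2-oxo-7-(triethylsilyloxy)octahydro-1H-inden-1-yl]methyl acetate
Conditions: Ac2O, DMAP, pyridine, CH2Cl2, 0 to 40 °C
Reagents that add atoms: acetic anhydride, CC(=O)OC(C)=O
Why: DMAP-catalysed acylation of the secondary aldol hydroxyl, done before the ketone is reduced so that the acetate ends up on the more hindered of the two secondary oxygens.

Step 23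
Reactants: 30 (the keto acetate of step 22)
Product: 31 (R)-[(1R,4S)-4-bromo-3,3-dimethyl-1-(triethylsilyloxy)cyclohexyl][(1S,2R,3aS,4S,7R,7aS)-4-bromo-2-hydroxy-3a,7-dimethyl-7-(triethylsilyloxy)octahydro-1H-inden-1-yl]methyl acetate
Conditions: LiAlH(Ot-Bu)3, THF, −78 to −40 °C; AcOH, then aq. potassium sodium tartrate
Reagents that add atoms: none
Why: Bulky hydride reduction of a 2-substituted cyclopentanone, in which the reagent should attack anti to the large side chain on the neighbouring carbon to give the cis (2R) alcohol; the acetate is not reduced at low temperature and the cold acidic quench guards against 1,3-acyl migration.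

Step 24
Reactants: 31 (the hydroxy acetate of step 23)
Product: 32 (R)-[(1R,4S)-4-bromo-1-hydroxy-3,3-dimethylcyclohexyl][(1S,2R,3aS,4S,7R,7aS)-4-bromo-2,7-dihydroxy-3a,7-dimethyloctahydro-1H-inden-1-yl]methyl acetate (CNP0166243.1)
Conditions: HF·pyridine, pyridine, THF, 0 °C to rt
Reagents that add atoms: none
Why: Fluoride cleavage of the two tertiary triethylsilyl ethers under buffered acidic conditions, which do not move the acetate between the syn-1,3 oxygens.

**Compound list**

1 | 2,2-dimethylcyclopentane-1,3-dione | CC1(C)C(=O)CCC1=O | starting material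
2 | (R)-3-hydroxy-2,2-dimethylcyclopentan-1-one | O=C1CC[C@@H](O)C1(C)C | intermediate
3 | (S)-3-bromo-2,2-dimethylcyclopentan-1-one | O=C1CC[C@H](Br)C1(C)C | intermediate
4 | lithium (3S)-3-bromo-1-(dibromomethyl)-2,2-dimethylcyclopentan-1-olate (both C1 epimers) | [Li+].[O-]C1(C(Br)Br)CC[C@H](Br)C1(C)C | intermediate
5 | lithium (4S)-4-bromo-3,3-dimethylcyclohex-1-en-1-olate | [Li+].[O-]C1=CC(C)(C)[C@@H](Br)CC1 | intermediate
6 | (S)-4-bromo-3,3-dimethylcyclohexan-1-one | O=C1CC[C@H](Br)C(C)(C)C1 | intermediate
7 | (4S)-4-bromo-5,5-dimethylcyclohex-1-en-1-yl trifluoromethanesulfonate | O=S(=O)(OC1=CC[C@H](Br)C(C)(C)C1)C(F)(F)F | intermediate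
8 | [(4S)-4-bromo-5,5-dimethylcyclohex-1-en-1-yl]methanol | OCC1=CC[C@H](Br)C(C)(C)C1 | intermediate
9 | [(1R,4S,6R)-4-bromo-3,3-dimethyl-7-oxabicyclo[4.1.0]heptan-1-yl]methanol | OC[C@@]1(O2)[C@H]2C[C@H](Br)C(C)(C)C1 | intermediate
10 | (1R,4S)-4-bromo-1-(hydroxymethyl)-3,3-dimethylcyclohexan-1-ol | OC[C@@]1(O)CC[C@H](Br)C(C)(C)C1 | intermediate
11 | (1R,4S)-4-bromo-3,3-dimethyl-1-(triethylsilyloxy)-1-[(triethylsilyloxy)methyl]cyclohexane | CC[Si](CC)(CC)OC[C@@]1(O[Si](CC)(CC)CC)CC[C@H](Br)C(C)(C)C1 | intermediate
12 | (1R,4S)-4-bromo-3,3-dimethyl-1-(triethylsilyloxy)cyclohexane-1-carbaldehyde | O=C[C@@]1(O[Si](CC)(CC)CC)CC[C@H](Br)C(C)(C)C1 | intermediate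
13 | 2-methylcyclohexane-1,3-dione | CC1C(=O)CCCC1=O | starting material
14 | allyl bromide | C=CCBr | starting material
15 | 2-allyl-2-methylcyclohexane-1,3-dione | C=CCC1(C)C(=O)CCCC1=O | intermediate
16 | (2R,3R)-2-allyl-3-hydroxy-2-methylcyclohexan-1-one | C=CC[C@]1(C)[C@H](O)CCCC1=O | intermediate
17 | (2S,3S)-2-allyl-3-bromo-2-methylcyclohexan-1-one | C=CC[C@]1(C)[C@@H](Br)CCCC1=O | intermediate
18 | (2S,3S)-3-bromo-2-methyl-2-(2-oxopropyl)cyclohexan-1-one | CC(=O)C[C@]1(C)[C@@H](Br)CCCC1=O | intermediate
19 | (7S,7aS)-7-bromo-7a-methyl-1,4,5,6,7,7a-hexahydro-2H-inden-2-one | O=C1C[C@]2(C)[C@@H](Br)CCCC2=C1 | intermediate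
20 | (7'S,7a'S)-7'-bromo-7a'-methyl-1',3',5',6',7',7a'-hexahydrospiro[[1,3]dioxolane-2,2'-indene] | C1COC2(O1)C[C@]3(C)[C@@H](Br)CCC=C3C2 | intermediate
21 | alkylborane from 20, BH2 on C4' and H on C3a', both on the face opposite the 7a'-methyl | C1COC2(O1)C[C@]3(C)[C@@H](Br)CC[C@H](B)[C@H]3C2 | intermediate
22 | (3a'S,7'S,7a'S)-7'-bromo-7a'-methylhexahydrospiro[[1,3]dioxolane-2,2'-inden]-4'(1'H)-one | C1COC2(O1)C[C@]3(C)[C@@H](Br)CCC(=O)[C@H]3C2 | intermediate
23 | (3a'S,4'R,7'S,7a'S)-7'-bromo-4',7a'-dimethyloctahydrospiro[[1,3]dioxolane-2,2'-inden]-4'-ol | C1COC2(O1)C[C@]3(C)[C@@H](Br)CC[C@@](C)(O)[C@H]3C2 | intermediate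
24 | (3aS,4R,7S,7aS)-7-bromo-4-hydroxy-4,7a-dimethyloctahydro-2H-inden-2-one | O=C1C[C@]2(C)[C@@H](Br)CC[C@@](C)(O)[C@H]2C1 | intermediate
25 | (4R,7S,7aS)-7-bromo-4-hydroxy-4,7a-dimethyl-1,4,5,6,7,7a-hexahydro-2H-inden-2-one | O=C1C[C@]2(C)[C@@H](Br)CC[C@@](C)(O)C2=C1 | intermediate
26 | (4R,7S,7aS)-7-bromo-4,7a-dimethyl-4-(triethylsilyloxy)-1,4,5,6,7,7a-hexahydro-2H-inden-2-one | O=C1C[C@]2(C)[C@@H](Br)CC[C@@](C)(O[Si](CC)(CC)CC)C2=C1 | intermediate
27 | (3aS,4R,7S,7aS)-7-bromo-2-[dimethyl(phenyl)silyloxy]-4,7a-dimethyl-4-(triethylsilyloxy)-3a,4,5,6,7,7a-hexahydro-1H-indene | C[Si](C)(c1ccccc1)OC2=C[C@@H]3[C@](C)(O[Si](CC)(CC)CC)CC[C@H](Br)[C@@]3(C)C2 | intermediate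
28 | dimethyl(phenyl)silyl ether of aldol 29 | C[Si](C)(c1ccccc1)O[C@H]([C@@H]1C(=O)C[C@]2(C)[C@@H](Br)CC[C@@](C)(O[Si](CC)(CC)CC)[C@@H]12)[C@@]1(O[Si](CC)(CC)CC)CC[C@H](Br)C(C)(C)C1 | intermediate
29 | (3R,3aS,4R,7S,7aS)-7-bromo-3-{(R)-[(1R,4S)-4-bromo-3,3-dimethyl-1-(triethylsilyloxy)cyclohexyl](hydroxy)methyl}-4,7a-dimethyl-4-(triethylsilyloxy)octahydro-2H-inden-2-one | O[C@H]([C@@H]1C(=O)C[C@]2(C)[C@@H](Br)CC[C@@](C)(O[Si](CC)(CC)CC)[C@@H]12)[C@@]1(O[Si](CC)(CC)CC)CC[C@H](Br)C(C)(C)C1 | intermediate
30 | acetate of 29 (keto acetate) | CC(=O)O[C@H]([C@@H]1C(=O)C[C@]2(C)[C@@H](Br)CC[C@@](C)(O[Si](CC)(CC)CC)[C@@H]12)[C@@]1(O[Si](CC)(CC)CC)CC[C@H](Br)C(C)(C)C1 | intermediate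
31 | bis(triethylsilyl) ether of the target (ring B carbinol free) | CC(=O)O[C@H]([C@@H]1[C@H](O)C[C@]2(C)[C@@H](Br)CC[C@@](C)(O[Si](CC)(CC)CC)[C@@H]12)[C@@]1(O[Si](CC)(CC)CC)CC[C@H](Br)C(C)(C)C1 | intermediate
32 | CNP0166243.1 | CC(=O)O[C@H]([C@@H]1[C@H](O)C[C@]2(C)[C@@H](Br)CC[C@@](C)(O)[C@@H]12)[C@@]1(O)CC[C@H](Br)C(C)(C)C1 | target

**Step count and risks**

Total: 24 steps. Longest linear sequence: 15 steps (steps 10 to 24); the ring C branch (steps 1 to 9) joins at step 21.

Steps most likely to fail:

Step 3. What may go wrong: bromine–lithium exchange or base-induced 1,3-elimination at the secondary C–Br bond during the organolithium stages, with loss of the stereocentre. The fallback inverts the order of ring enlargement and C–Br formation. It sets out from 2, which is silylated (t-BuMe2SiOTf, 2,6-lutidine) to (R)-3-(tert-butyldimethylsilyloxy)-2,2-dimethylcyclopentan-1-one F1. The same carbenoid homologation on this halogen-free ketone should give (R)-4-(tert-butyldimethylsilyloxy)-3,3-dimethylcyclohexan-1-one F2. Bu4NF then frees (R)-4-hydroxy-3,3-dimethylcyclohexan-1-one F3, and the bromide is introduced with inversion on the six-membered ring (CBr4, (n-C8H17)3P), coming back to the route at 6.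

Step 12 (the same concern applies to step 2). What may go wrong: elimination to the cyclohexene and 1,2-shift from the quaternary carbon outrun substitution at the neopentyl carbinol carbon of the six-membered ring. The fallback does the substitution on a cyclopentanol and then enlarges the ring. It sets out from allyl bromide 14, which allylates purchased 2-methylcyclopentane-1,3-dione F4 (aq. NaOH) to 2-allyl-2-methylcyclopentane-1,3-dione F5. The oxazaborolidine reduction of step 11 should give (2R,3R)-2-allyl-3-hydroxy-2-methylcyclopentan-1-one F6, and bromination with inversion (CBr4, (n-C8H17)3P) gives (2S,3S)-2-allyl-3-bromo-2-methylcyclopentan-1-one F7. Homologation with Me3SiCHN2 and BF3·OEt2, in which the methylene α-carbon migrates, followed by protodesilylation on work-up, comes back to the route at 17.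

Step 21. What may go wrong: poor simple diastereoselection at the new carbinol carbon in the fluoride-promoted aldol, or retro-aldol of the hindered adduct under the basic conditions. The fallback sets the carbinol centres by reduction instead. It sets out from 27 and 12: a BF3·OEt2 Mukaiyama aldol gives the β-hydroxy ketone as a mixture of carbinol epimers F8, and Dess–Martin oxidation converges both on the β-diketone F9. LiAlH(Ot-Bu)3 reduces the ring carbonyl anti to the acyl group to the ring B hydroxy ketone F10, and Et2BOMe/NaBH4 (Narasaka–Prasad reduction) reduces the side-chain ketone to the syn-1,3-diol F11. Et3SiCl/imidazole silylates the less hindered ring hydroxyl to F12, Ac2O/DMAP gives the acetate F13, and HF·pyridine comes back to the route at 32.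

**Further compounds**

F1 | step 3 | (R)-3-(tert-butyldimethylsilyloxy)-2,2-dimethylcyclopentan-1-one | O=C1CC[C@@H](O[Si](C)(C)C(C)(C)C)C1(C)C
F2 | step 3 | (R)-4-(tert-butyldimethylsilyloxy)-3,3-dimethylcyclohexan-1-one | O=C1CC[C@@H](O[Si](C)(C)C(C)(C)C)C(C)(C)C1
F3 | step 3 | (R)-4-hydroxy-3,3-dimethylcyclohexan-1-one | O=C1CC[C@@H](O)C(C)(C)C1
F4 | step 12 | 2-methylcyclopentane-1,3-dione (purchased) | CC1C(=O)CCC1=O
F5 | step 12 | 2-allyl-2-methylcyclopentane-1,3-dione | C=CCC1(C)C(=O)CCC1=O
F6 | step 12 | (2R,3R)-2-allyl-3-hydroxy-2-methylcyclopentan-1-one | C=CC[C@]1(C)[C@H](O)CCC1=O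
F7 | step 12 | (2S,3S)-2-allyl-3-bromo-2-methylcyclopentan-1-one | C=CC[C@]1(C)[C@@H](Br)CCC1=O
F8 | step 21 | aldol 29 as a mixture of epimers at the side-chain carbinol carbon | OC([C@@H]1C(=O)C[C@]2(C)[C@@H](Br)CC[C@@](C)(O[Si](CC)(CC)CC)[C@@H]12)[C@@]1(O[Si](CC)(CC)CC)CC[C@H](Br)C(C)(C)C1
F9 | step 21 | β-diketone (ring B ketone and side-chain ketone) | O=C([C@@H]1C(=O)C[C@]2(C)[C@@H](Br)CC[C@@](C)(O[Si](CC)(CC)CC)[C@@H]12)[C@@]1(O[Si](CC)(CC)CC)CC[C@H](Br)C(C)(C)C1
F10 | step 21 | ring B hydroxy ketone (side-chain ketone kept) | O=C([C@@H]1[C@H](O)C[C@]2(C)[C@@H](Br)CC[C@@](C)(O[Si](CC)(CC)CC)[C@@H]12)[C@@]1(O[Si](CC)(CC)CC)CC[C@H](Br)C(C)(C)C1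
F11 | step 21 | syn-1,3-diol | O[C@H]([C@@H]1[C@H](O)C[C@]2(C)[C@@H](Br)CC[C@@](C)(O[Si](CC)(CC)CC)[C@@H]12)[C@@]1(O[Si](CC)(CC)CC)CC[C@H](Br)C(C)(C)C1
F12 | step 21 | diol with the ring B hydroxyl as triethylsilyl ether | O[C@H]([C@@H]1[C@H](O[Si](CC)(CC)CC)C[C@]2(C)[C@@H](Br)CC[C@@](C)(O[Si](CC)(CC)CC)[C@@H]12)[C@@]1(O[Si](CC)(CC)CC)CC[C@H](Br)C(C)(C)C1
F13 | step 21 | tris(triethylsilyl) ether of the target | CC(=O)O[C@H]([C@@H]1[C@H](O[Si](CC)(CC)CC)C[C@]2(C)[C@@H](Br)CC[C@@](C)(O[Si](CC)(CC)CC)[C@@H]12)[C@@]1(O[Si](CC)(CC)CC)CC[C@H](Br)C(C)(C)C1
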